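**Assumption:** the target has no stereocentres (both CMe2 carbons are achiral), so no stereocontrol is needed. The route is built on regiochemical assumptions that are stated in the Why lines of the steps where they matter.

## Retrosynthetic overview
1. Target ← global removal of a MOM ether and a peri-OMe from the pentacyclic core **21**.
2. The furan ring is formed last by intramolecular Pd-catalysed C–H arylation (aryl bromide onto chromone C3–H) of the 2-aryloxychromone **20**.
3. The key late coupling is SNAr of the ring-A phenol **19** on the 2-methylsulfonylchromone **11**.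
4. Fragment **11** is built from resorcinol. Directed ortho-metalation (DoM) and Ir-borylation/oxidation give a symmetric 4-hydroxy-2,6-dimethoxyacetophenone. The chroman is then formed by prenal annulation and hydrogenation, and the pyranone by the CS2 route.
5. Fragment **19** is built from benzoquinone. Thiele–Winter acetoxylation gives a hydroxyquinone, which is annulated with prenal to the chromene quinone. Bromide addition and mono-MOM protection follow.

## Route

**Fragment B (Steps 1–8)**

**Step 1**
Reactants: 1 resorcinol
Product: 2 1,3-dimethoxybenzene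
Conditions: MeI, K2CO3, acetone, reflux
Reagents that add atoms: iodomethane, CI
Why: Williamson bis-O-methylation; no stereocentre.

**Step 2**
Reactants: 2; 3 N-methoxy-N-methylacetamide
Product: 4 1-(2,6-dimethoxyphenyl)ethan-1-one
Conditions: n-BuLi, THF, 0 °C; then 3, −78 → 25 °C
Reagents that add atoms: none beyond reactant 3 (CC(=O)N(C)OC)
Why: DoM puts lithium at C2, between the two OMe groups, and the Weinreb amide gives the ketone without over-addition.

**Step 3**
Reactants: 4
Product: 5 1-(4-hydroxy-2,6-dimethoxyphenyl)ethan-1-one
Conditions: B2pin2, [Ir(OMe)cod]2, dtbpy, THF, 80 °C; then NaBO3·4H2O, THF/H2O, 25 °C (one pot, Bpin ester not isolated)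
Reagents that add atoms: hydrogen peroxide equivalent from perborate, OO (supplies the phenol O)
Why: Ir-catalysed C–H borylation is sterically controlled and goes to C4, which has two neighbouring C–H bonds. Oxidation of C–B then gives the symmetric phenol, so the two OMe groups stay equivalent until annulation.

**Step 4**
Reactants: 5; 6 prenal (3-methyl-2-butenal)
Product: 7 1-(5,7-dimethoxy-2,2-dimethyl-2H-chromen-6-yl)ethan-1-one
Conditions: pyridine, 130 °C, sealed tube
Reagents that add atoms: none (prenal is reactant 6)
Why: Phenol–enal Knoevenagel condensation followed by oxa-6π-electrocyclisation. Both ortho positions of 5 are equivalent, so there is no regiochemical issue.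

**Step 5**
Reactants: 7
Product: 8 1-(5,7-dimethoxy-2,2-dimethylchroman-6-yl)ethan-1-one
Conditions: H2 (1 atm), 10% Pd/C, EtOAc, 25 °C
Reagents that add atoms: none
Why: The chromene C=C is hydrogenated here, before the ring-A chromene exists, so the two pyran rings can be differentiated. The hindered acetophenone is untouched.

**Step 6**
Reactants: 8
Product: 9 1-(5-hydroxy-7-methoxy-2,2-dimethylchroman-6-yl)ethan-1-one
Conditions: BCl3 (1.1 equiv), CH2Cl2, −78 → −20 °C
Reagents that add atoms: none
Why: Acetyl-chelated BCl3 demethylation. The C5-OMe, flanked by the C4a-alkyl and the acetyl, is the most strained and Lewis-basic, so it is cleaved selectively. This frees the oxygen that must become the pyranone O (assumption).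

**Step 7**
Reactants: 9
Product: 10 5-methoxy-2-(methylthio)chromone with a 2,2-dimethyl-3,4-dihydropyran fused across C7–C8 (O on C7, CH2 on C8)
Conditions: NaH (3 equiv), CS2, DMF, 0 °C; then MeI (2.2 equiv), 0 → 25 °C
Reagents that add atoms: carbon disulfide, S=C=S; iodomethane, CI
Why: The ketone enolate adds to CS2 and S-methylation gives the dithioester. The phenoxide closes onto C=S (6-exo), and the expelled/retained sulfur is methylated to give the 2-SMe chromone (ketene-dithioacetal-type chromone synthesis).

**Step 8**
Reactants: 10
Product: 11 2-(methylsulfonyl) analogue of 10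
Conditions: mCPBA (2.5 equiv), CH2Cl2, 0 → 25 °C
Reagents that add atoms: mCPBA, OOC(=O)c1cccc(Cl)c1
Why: Sulfide to sulfone oxidation, which makes C2 a strong SNAr electrophile. There is no alkene present at this stage, so no epoxidation competes.

**Fragment A (Steps 9–15)**

**Step 9**
Reactants: 12 1,4-benzoquinone
Product: 13 1,2,4-triacetoxybenzene
Conditions: Ac2O, cat. H2SO4, 0 → 25 °C
Reagents that add atoms: acetic anhydride, CC(=O)OC(C)=O
Why: Thiele–Winter acetoxylation; 1,4-addition of AcOH followed by enol acetylation and aromatisation.

**Step 10**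
Reactants: 13
Product: 14 benzene-1,2,4-triol
Conditions: aq. HCl, MeOH, reflux, N2
Reagents that add atoms: none
Why: Acid hydrolysis of the three aryl acetates; the triol is oxygen-sensitive and used at once.

**Step 11**
Reactants: 14
Product: 15 2-hydroxy-1,4-benzoquinone
Conditions: Ag2O, Et2O, 25 °C
Reagents that add atoms: none
Why: Two-electron oxidation of the triol. This fixes the hydroquinone-type O atoms (C=O at C1 and C4) and the enolic 2-OH, which will become the ring-A O pattern.

**Step 12**
Reactants: 15; 6 prenal
Product: 16 2,2-dimethyl-2H-chromene-5,8-dione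
Conditions: ethylenediammonium diacetate (EDDA, 10 mol%), toluene, 80 °C
Reagents that add atoms: none (prenal is reactant 6)
Why: Knoevenagel condensation at the vinylogous-acid C3 followed by oxa-6π-electrocyclisation. The only nucleophilic C–H is C3, so the pyran forms between C2–O and C3.

**Step 13**
Reactants: 16
Product: 17 6-bromo-2,2-dimethyl-2H-chromene-5,8-dione
Conditions: LiBr, AcOH, MeCN, 25 °C; then MnO2, CH2Cl2
Reagents that add atoms: lithium bromide, [Li+].[Br-]
Why: Conjugate addition of bromide, then re-oxidation of the bromohydroquinone. C5=O is deactivated as a vinylogous ester through O1, so Br− adds at C6, which is β to the C8 carbonyl (assumption).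

**Step 14**
Reactants: 17
Product: 18 6-bromo-2,2-dimethyl-2H-chromene-5,8-diol
Conditions: Na2S2O4, Et2O/H2O, 25 °C
Reagents that add atoms: none
Why: Quinone to hydroquinone reduction; the hydroquinone is used immediately.

**Step 15**
Reactants: 18
Product: 19 6-bromo-8-(methoxymethoxy)-2,2-dimethyl-2H-chromen-5-ol
Conditions: MOMCl (1.0 equiv), iPr2NEt, CH2Cl2, −20 → 0 °C, N2
Reagents that add atoms: chloromethyl methyl ether, ClCOC
Why: Mono-O-alkylation goes at the less hindered C8-OH. The C5-OH is flanked by Br and the peri vinyl group, so it stays free for the SNAr (assumption).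

**Coupling and end game (Steps 16–18)**

**Step 16**
Reactants: 11; 19
Product: 20 2-aryloxychromone (ring-A aryl = 6-bromo-8-MOMO-2,2-dimethyl-2H-chromen-5-yl)
Conditions: K2CO3, DMF, 50 °C
Reagents that add atoms: none
Why: Key fragment coupling by addition–elimination SNAr. The phenoxide attacks C2, the β-position of the enone, and methanesulfinate leaves; no stereocentre is formed.

**Step 17**
Reactants: 20
Product: 21 pentacyclic core with OMOM on ring A and OMe on ring B
Conditions: Pd(OAc)2 (10 mol%), PCy3·HBF4 (20 mol%), K2CO3, PivOH (30 mol%), DMA, 130 °C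
Reagents that add atoms: none
Why: Intramolecular direct arylation by concerted metalation–deprotonation (CMD). Oxidative addition into ArBr gives a six-membered palladacycle through the ether O that C–H-activates the nucleophilic enol-ether C3–H. Reductive elimination closes the furan; no stereocentre is formed.

**Step 18**
Reactants: 21
Product: 22 Formosanatin D
Conditions: BCl3 (4 equiv), CH2Cl2, −78 → 0 °C, then MeOH quench
Reagents that add atoms: none
Why: BCl3 cleaves the MOM ether and the chelated peri-OMe (demethylation by BCl3); the 2,2-dimethylchromene survives at low temperature and short reaction time.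

## Compound list
1 | resorcinol | Oc1cccc(O)c1 | starting material
2 | 1,3-dimethoxybenzene | COc1cccc(OC)c1 | intermediate
3 | N-methoxy-N-methylacetamide | CC(=O)N(C)OC | starting material
4 | 1-(2,6-dimethoxyphenyl)ethan-1-one | CC(=O)c1c(OC)cccc1OC | intermediate
5 | 1-(4-hydroxy-2,6-dimethoxyphenyl)ethan-1-one | CC(=O)c1c(OC)cc(O)cc1OC | intermediate
6 | prenal | CC(C)=CC=O | starting material
7 | 1-(5,7-dimethoxy-2,2-dimethyl-2H-chromen-6-yl)ethan-1-one | CC(=O)c1c(OC)cc2OC(C)(C)C=Cc2c1OC | intermediate
8 | 1-(5,7-dimethoxy-2,2-dimethylchroman-6-yl)ethan-1-one | CC(=O)c1c(OC)cc2OC(C)(C)CCc2c1OC | intermediate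
9 | 1-(5-hydroxy-7-methoxy-2,2-dimethylchroman-6-yl)ethan-1-one | CC(=O)c1c(OC)cc2OC(C)(C)CCc2c1O | intermediate
10 | 2-(methylthio)chromone, dimethyldihydropyran-fused, 5-OMe | CSC1=CC(=O)c2c(OC)cc3OC(C)(C)CCc3c2O1 | intermediate
11 | 2-(methylsulfonyl) analogue of 10 | CS(=O)(=O)C1=CC(=O)c2c(OC)cc3OC(C)(C)CCc3c2O1 | intermediate
12 | 1,4-benzoquinone | O=C1C=CC(=O)C=C1 | starting material
13 | 1,2,4-triacetoxybenzene | CC(=O)Oc1ccc(OC(C)=O)c(OC(C)=O)c1 | intermediate
14 | benzene-1,2,4-triol | Oc1ccc(O)c(O)c1 | intermediate
15 | 2-hydroxy-1,4-benzoquinone | O=C1C=CC(=O)C(O)=C1 | intermediate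
16 | 2,2-dimethyl-2H-chromene-5,8-dione | CC1(C)C=CC2=C(O1)C(=O)C=CC2=O | intermediate
17 | 6-bromo-2,2-dimethyl-2H-chromene-5,8-dione | CC1(C)C=CC2=C(O1)C(=O)C=C(Br)C2=O | intermediate
18 | 6-bromo-2,2-dimethyl-2H-chromene-5,8-diol | CC1(C)C=Cc2c(O)c(Br)cc(O)c2O1 | intermediate
19 | 6-bromo-8-(methoxymethoxy)-2,2-dimethyl-2H-chromen-5-ol | CC1(C)C=Cc2c(O)c(Br)cc(OCOC)c2O1 | intermediate
20 | 2-aryloxychromone from coupling of 11 and 19 | COc1cc2OC(C)(C)CCc2c2OC(Oc3c(Br)cc(OCOC)c4OC(C)(C)C=Cc34)=CC(=O)c12 | intermediate
21 | MOM/Me-protected pentacyclic core | CC1(C)C=Cc2c(c(OCOC)cc3c2oc2oc4c5c(cc(OC)c4c(=O)c23)OC(C)(C)CC5)O1 | intermediate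
22 | Formosanatin D | CC1(C)C=Cc2c(c(O)cc3c2oc2oc4c5c(cc(O)c4c(=O)c23)OC(C)(C)CC5)O1 | target

## Step counts
- Total steps: 18.
- Longest linear sequence: 11 (resorcinol, Steps 1–8, then 16–18). The benzoquinone arm is 7 steps plus the final 3, so 10.

## Three steps most likely to fail
1. **Step 17 (Pd direct arylation).** The electron-rich aryl bromide may undergo slow oxidative addition or competing hydrodebromination.
   - Fallback: a different mechanism, base-mediated homolytic aromatic substitution of the aryl bromide (KOtBu, 1,10-phenanthroline, benzene, 80 °C).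
2. **Step 6 (chelation-controlled mono-demethylation).** The selectivity for the hindered C5-OMe is assumed, and BCl3 may open the tertiary chroman ether.
   - Fallback: remove both methyls (BBr3), then differentiate the two OH groups by steric control, with TBSCl/imidazole silylating the less hindered C7-OH. Carry the TBS group through and remove it with TBAF at the end.
3. **Step 18 (global deprotection).** BCl3 may damage the acid-sensitive 2,2-dimethylchromene or the ketene-acetal-type C2.
   - Fallback: change the protecting strategy. Use MOM ethers on both rings (ring-B 7-O as MOM from a bis-MOM resorcinol route) and remove them with ZnBr2/n-PrSH at 0 °C, avoiding strong Lewis acids.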